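I set a neighbour flask with 0.12 M of coupling partner beside this one with 0.300 M, looking for a number that would carry from one to the other.

    coupling partner + right-handed substrate → right-handed product (k1 = 0.72 /M/h)
    coupling partner + left-handed substrate → left-handed product (k2 = 1.4 /M/h)
    left-handed product ⇌ right-handed product (k3 = 1.3 /h)
    left-handed substrate ⇌ right-handed substrate (k4 = 0.13 /h)
    coupling partner → decomposed reagent (k5 = 2.2 /h)

left-handed substrate 0.10 M; coupling partner 0.300 M (in portions, 4); right-handed substrate 0.10 M; time 15 d; the portions of coupling partner follow each other after 40 min, the first at the start

- the state of affairs at 15 d: stopped, and by what, or still going (the coupling partner has run out first / forward and back rates have come level / all of the left-handed substrate has reacted / it is still moving)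
- share of the left-handed substrate and right-handed substrate together used up at 15 d
- left-handed product at 15 d, in percent of the left-handed substrate and right-handed substrate together charged

- coupling partner is single-handed; left-handed substrate and right-handed substrate are mirror images of each other, charged as a racemate, each of them at the stated concentration
- the reaction counts as stopped when no species that holds the left-handed substrate and right-handed substrate together changes by six tenths of a point or more over the second half of the time
- run time (flask): 15 d
- the handed part of coupling partner does not stay in what it makes, so the products of the two hands are mirror images too

I turned the constants into times at the charged amounts, holding the substrates at their charge in a pseudo-first-order view. In this flask the coupling partner decomposed with a time of 0.455 h and met the two substrates together with a time of 4.72 h, so decomposition was faster by about ten times. That gave 8.79 %: the capture share, the coupling rate over coupling plus decomposition, which, with the substrates held at their charge, is the part of the coupling partner that reaches a substrate.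

I then went through the settings. The charge of coupling partner I expected to act in proportion, and 0.300 M times the capture share, over the 0.200 M of substrates, gave me 13.2 % conversion, which I expected to be high, since the coupling uses up the substrates I had held fixed. The portions came 40 min apart, longer than the decomposition half-life of 18.9 min, so I gave each portion much the same fork and expected their spacing to matter little. Lengthening the time I also expected to change little, since 18.9 min is far shorter than 15 d. The products relax into each other with a half-life of 0.267 h, far shorter than 15 d, so I let them share the conversion equally, which gave 6.60 % left-handed product.

The forecast gave the coupling partner has run out first, 12.4 % and 6.2 %, on the ground that “The coupling partner decomposes about ten times faster than it couples”; its conversion stood below mine.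

The flask gave the coupling partner has run out first, 12.4 % and 6.18 %. In this flask, coupling ran while coupling partner stood there: the left-handed coupling reached the midpoint of its turnover at 0.0580 d and had 100 % of it behind it at 7.50 d, when coupling partner stood at 0 %. Each product then stood at 6.18 %, and decomposed reagent at 0.275 M. Read back from the conversion, the capture share over the whole run of this flask was 8.24 %, whereas my 8.79 % was reckoned for substrates at their charge, and the left-handed substrate ended at 88 % of its own. Carried to the neighbour flask, my 8.79 % gave 5.27 %, and that flask reached 5.14 %.

(The constants were set for the occasion; the flask was simulated.)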